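**Assumption:** the only stereocentre is C3 of the chroman ring, and the given SMILES makes it R. All phenols are carried unprotected, and commercial 2,4,6-trihydroxyacetophenone hydrate is dried before use. The route is a paper proposal; no step has been run.

## Retrosynthetic overview

1. 10 ⇒ 7 + 8: the chalcone C=C comes from a Claisen–Schmidt condensation, placed last so the cyclisation-prone 2',6'-dihydroxychalcone sees no further chemistry.
2. 7 ⇒ 5: the C3 carbinol comes from a chroman-3-one by catalyst-controlled CBS reduction, which sets 3R.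
3. 5 ⇒ 3 (key step): the C4–C4a bond joins an arene carbon and a ketone α-carbon, both normally nucleophilic. The α-carbon is made electrophilic as an α-oxo gold carbene (an enolonium equivalent) generated by oxidising a terminal alkyne.
4. 3 ⇒ 1 + 2: para-selective O-alkylation of phloroacetophenone with a tertiary propargylic chloride.
5. Ring order: both benzene rings are bought; the pyran ring is the only ring formed (step 2).

## Route

**Step 1**
Reactants: 1 2,4,6-trihydroxyacetophenone; 2 3-chloro-3-methylbut-1-yne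
Product: 3 1-[2,6-dihydroxy-4-(2-methylbut-3-yn-2-yloxy)phenyl]ethan-1-one
Conditions: 2 (1.2 equiv), CuCl2·2H2O (1 mol %), DBU (1.15 equiv), MeCN, 0 °C
Reagents that add atoms: none
Why: Copper-catalysed propargylic substitution (Godfrey-type O-propargylation through a copper acetylide/allenylidene) occurs at the para hydroxyl, which is the most acidic and the only one not hydrogen-bonded to the acetyl group, so one equivalent of base gives the symmetric mono-ether; no stereocentre is formed.

**Step 2**
Reactants: 3 1-[2,6-dihydroxy-4-(2-methylbut-3-yn-2-yloxy)phenyl]ethan-1-one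
Product: 5 6-acetyl-5,7-dihydroxy-2,2-dimethylchroman-3-one, via α-oxo gold carbene 4 (not isolated)
Conditions: (Me4tBuXPhos)AuNTf2 (5 mol %; Me4tBuXPhos = di-tert-butyl(2',4',6'-triisopropyl-3,4,5,6-tetramethylbiphenyl-2-yl)phosphine), 2,6-dichloropyridine N-oxide (2 equiv), ClCH2CH2Cl, 0 °C to rt
Reagents that add atoms: 2,6-dichloropyridine N-oxide, [O-][n+]1c(Cl)cccc1Cl
Why: In this gold-catalysed alkyne oxidation the N-oxide adds to the internal carbon of the gold-bound alkyne and loses 2,6-dichloropyridine to give carbene 4, an enolonium (α-keto cation) equivalent, whose electrophilic carbon is attacked by the neighbouring electron-rich ring carbon (intramolecular Friedel–Crafts-type arylation, then protodeauration) to close the pyranone; the two ortho positions are equivalent, so one regioisomer forms and no stereocentre is created.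

**Step 3**
Reactants: 5 6-acetyl-5,7-dihydroxy-2,2-dimethylchroman-3-one
Product: 7 1-[(3R)-3,5,7-trihydroxy-2,2-dimethyl-3,4-dihydro-2H-chromen-6-yl]ethan-1-one, via catecholboryl ether 6 (not isolated)
Conditions: (S)-2-methyl-CBS-oxazaborolidine (0.3 equiv), catecholborane (3 equiv), CH2Cl2/toluene, −78 to −30 °C; then MeOH, pH 7 buffer
Reagents that add atoms: none
Why: In this Corey–Bakshi–Shibata reduction the ketone binds the catalyst boron anti to the quaternary C2 (large group) with the C4 methylene as the small group, so the (S)-catalyst gives the 3R alcohol (same sense as acetophenone or pinacolone giving the R alcohols); the doubly ortho-substituted, hydrogen-bonded aryl methyl ketone is too hindered and electron-rich to compete, and catecholborane bound to a phenol carries no B–H, so it cannot deliver hydride to the acetyl group.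

**Step 4**
Reactants: 7 1-[(3R)-3,5,7-trihydroxy-2,2-dimethyl-3,4-dihydro-2H-chromen-6-yl]ethan-1-one; 8 4-hydroxybenzaldehyde
Product: 10 (2E)-3-(4-hydroxyphenyl)-1-[(3R)-3,5,7-trihydroxy-2,2-dimethyl-3,4-dihydro-2H-chromen-6-yl]prop-2-en-1-one, via aldol adduct 9 (not isolated)
Conditions: LiN(SiMe3)2 (6 equiv), THF, −78 °C to rt; then 1 M HCl to pH 4, 0 °C
Reagents that add atoms: none
Why: In this Claisen–Schmidt (crossed aldol) condensation excess amide base converts every OH to its lithium salt and then forms the methyl-ketone enolate, which adds to the non-enolisable aldehyde, and E1cB dehydration of aldolate 9 gives the conjugated E-enone; C3 is remote and untouched, and the aprotic medium with a cold, mildly acidic quench limits oxa-Michael closure to the flavanone.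

## Compound list

1 | 2,4,6-trihydroxyacetophenone | CC(=O)c1c(O)cc(O)cc1O | starting material
2 | 3-chloro-3-methylbut-1-yne | CC(C)(Cl)C#C | starting material
3 | 1-[2,6-dihydroxy-4-(2-methylbut-3-yn-2-yloxy)phenyl]ethan-1-one | CC(=O)c1c(O)cc(OC(C)(C)C#C)cc1O | intermediate
4 | [3-(4-acetyl-3,5-dihydroxyphenoxy)-3-methyl-2-oxobutylidene](Me4tBuXPhos)gold cation, the α-oxo gold carbene formed in the flask (NTf2 counter-ion) | CC(=O)c1c(O)cc(OC(C)(C)C(=O)C=[Au][P+](C(C)(C)C)(C(C)(C)C)c2c(C)c(C)c(C)c(C)c2-c2c(C(C)C)cc(C(C)C)cc2C(C)C)cc1O | intermediate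
5 | 6-acetyl-5,7-dihydroxy-2,2-dimethylchroman-3-one (6-acetyl-5,7-dihydroxy-2,2-dimethyl-2H-chromen-3(4H)-one) | CC(=O)c1c(O)cc2OC(C)(C)C(=O)Cc2c1O | intermediate
6 | 1-[(3R)-3-(1,3,2-benzodioxaborol-2-yloxy)-5,7-dihydroxy-2,2-dimethyl-3,4-dihydro-2H-chromen-6-yl]ethan-1-one, formed in the flask | CC1(C)Oc2cc(O)c(C(C)=O)c(O)c2C[C@H]1OB1Oc2ccccc2O1 | intermediate
7 | 1-[(3R)-3,5,7-trihydroxy-2,2-dimethyl-3,4-dihydro-2H-chromen-6-yl]ethan-1-one | CC1(C)Oc2cc(O)c(C(C)=O)c(O)c2C[C@H]1O | intermediate
8 | 4-hydroxybenzaldehyde | O=Cc1ccc(O)cc1 | starting material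
9 | 3-hydroxy-3-(4-hydroxyphenyl)-1-[(3R)-3,5,7-trihydroxy-2,2-dimethyl-3,4-dihydro-2H-chromen-6-yl]propan-1-one, both epimers at the new carbinol carbon, formed in the flask as lithium salts | CC1(C)Oc2cc(O)c(C(=O)CC(O)c3ccc(O)cc3)c(O)c2C[C@H]1O | intermediate
10 | (2E)-3-(4-hydroxyphenyl)-1-[(3R)-3,5,7-trihydroxy-2,2-dimethyl-3,4-dihydro-2H-chromen-6-yl]prop-2-en-1-one | CC1(C)Oc2cc(O)c(C(=O)/C=C/c3ccc(O)cc3)c(O)c2C[C@H]1O | target

## Totals and risks

Total step count: 4. Longest linear sequence: 4 steps (1 → 3 → 5 → 7 → 10); compounds 2 and 8 are bought.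

**Step 2 (key cyclisation).** The ring is very electron-rich, so direct gold-catalysed hydroarylation to the 2H-chromene, O–H insertion of the carbene, or catalyst binding by the phenols may win. The fallback sets out from 3 and comes back at 5. Both phenols of 3 are acetylated (Ac2O, pyridine, DMAP cat., CH2Cl2) to give 2-acetyl-5-[(2-methylbut-3-yn-2-yl)oxy]-1,3-phenylene diacetate F1. The less nucleophilic ring should no longer attack the gold-bound alkyne but should still capture the far more electrophilic α-oxo carbene, so the same oxidant and catalyst give 6-acetyl-2,2-dimethyl-3-oxo-3,4-dihydro-2H-chromene-5,7-diyl diacetate F2. Brief methanolysis (K2CO3, MeOH, 0 °C) then returns 5.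

**Step 3 (asymmetric reduction).** The free phenols may consume or degrade the boron reagents, the aryl ketone may be touched, or the ee may be too low. The fallback sets out from 5 and comes back at 7, replacing asymmetric induction by resolution. NaBH4 (MeOH, 0 °C) reduces only the unhindered dialkyl ketone and gives racemic 1-(3,5,7-trihydroxy-2,2-dimethyl-3,4-dihydro-2H-chromen-6-yl)ethan-1-one F3. Preparative chiral SFC (amylose tris(3,5-dimethylphenylcarbamate) phase, CO2/MeOH) delivers 7, at a ceiling of 50 % yield. The unwanted 1-[(3S)-3,5,7-trihydroxy-2,2-dimethyl-3,4-dihydro-2H-chromen-6-yl]ethan-1-one F4 is set aside.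

**Step 4 (unprotected condensation).** The polyanion of 7 may not enolise cleanly, and the 2',6'-dihydroxychalcone can close to the flavanone during reaction or work-up. The fallback sets out from 7 and comes back at 10. The two phenols are masked selectively over the secondary alcohol (NaH 2.1 equiv, MOMCl 2.2 equiv, DMF, 0 °C) to give 1-[(3R)-3-hydroxy-5,7-bis(methoxymethoxy)-2,2-dimethyl-3,4-dihydro-2H-chromen-6-yl]ethan-1-one F5. A classical Claisen–Schmidt condensation with 8 (KOH, EtOH/H2O, rt) gives (2E)-1-[(3R)-3-hydroxy-5,7-bis(methoxymethoxy)-2,2-dimethyl-3,4-dihydro-2H-chromen-6-yl]-3-(4-hydroxyphenyl)prop-2-en-1-one F6, which cannot cyclise because neither ortho oxygen is free. Short treatment with 3 M HCl in MeOH at rt removes both MOM groups and returns 10.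

## Further compounds

F1 | step 2 | 2-acetyl-5-[(2-methylbut-3-yn-2-yl)oxy]-1,3-phenylene diacetate | CC(=O)Oc1cc(OC(C)(C)C#C)cc(OC(C)=O)c1C(C)=O
F2 | step 2 | 6-acetyl-2,2-dimethyl-3-oxo-3,4-dihydro-2H-chromene-5,7-diyl diacetate | CC(=O)Oc1cc2OC(C)(C)C(=O)Cc2c(OC(C)=O)c1C(C)=O
F3 | step 3 | racemic 1-(3,5,7-trihydroxy-2,2-dimethyl-3,4-dihydro-2H-chromen-6-yl)ethan-1-one | CC1(C)Oc2cc(O)c(C(C)=O)c(O)c2CC1O
F4 | step 3 | 1-[(3S)-3,5,7-trihydroxy-2,2-dimethyl-3,4-dihydro-2H-chromen-6-yl]ethan-1-one | CC1(C)Oc2cc(O)c(C(C)=O)c(O)c2C[C@@H]1O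
F5 | step 4 | 1-[(3R)-3-hydroxy-5,7-bis(methoxymethoxy)-2,2-dimethyl-3,4-dihydro-2H-chromen-6-yl]ethan-1-one | CC1(C)Oc2cc(OCOC)c(C(C)=O)c(OCOC)c2C[C@H]1O
F6 | step 4 | (2E)-1-[(3R)-3-hydroxy-5,7-bis(methoxymethoxy)-2,2-dimethyl-3,4-dihydro-2H-chromen-6-yl]-3-(4-hydroxyphenyl)prop-2-en-1-one | CC1(C)Oc2cc(OCOC)c(C(=O)/C=C/c3ccc(O)cc3)c(OCOC)c2C[C@H]1O
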